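## Retrosynthetic overview

1. The target comes from its tris-TBS ether by buffered fluoride desilylation in the last step.
2. The butenolide, the only ring made, is closed by one crossed aldol–lactonization that forms C2–C3 and O1–C5 of the 2,5-dihydrofuran-2-carboxylate. The nucleophile is a latent catechol-ring arylpyruvate (an arylidene dioxolanone) and the electrophile is the phenol-ring methyl arylpyruvate. A cinchona squaramide with a 4-nitrophenoxide acyl relay sets the quaternary C2 as (R).
3. Both pyruvate units come from an aryl aldehyde and 2,2-dimethyl-1,3-dioxolan-4-one by aldol/elimination; the electrophile is then released by methanolysis.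
4. Both aldehydes come from bought bromo(hydroxy)benzaldehydes by silylation and Stille prenylation.
5. Ring order: the two arenes are bought; the butenolide is formed in the penultimate step.

Assumption: the stereocenter in the SMILES is read as (R) at C2 of the furan-2-carboxylate, and compounds 1, 3, 5 and 10 are bought. Abbreviations: TBS = tert-butyldimethylsilyl, TBSO = its ether, prenyl = 3-methylbut-2-en-1-yl.

## Route

Step 1
Reactants: 1 3-bromo-4-hydroxybenzaldehyde
Product: 2 3-bromo-4-(TBSO)benzaldehyde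
Conditions: TBSCl (1.2 equiv), imidazole (2.5 equiv), DMF, rt
Reagents that add atoms: tert-butyldimethylsilyl chloride (TBSCl), CC(C)(C)[Si](C)(C)Cl
Why: Imidazole-promoted silylation of the phenol masks the acidic OH before the organometallic and enolate steps, and the aldehyde and aryl bromide are inert to it.

Step 2
Reactants: 2 3-bromo-4-(TBSO)benzaldehyde; 3 tributyl(3-methylbut-2-en-1-yl)stannane
Product: 4 4-(TBSO)-3-prenylbenzaldehyde
Conditions: Pd(PPh3)4 (5 mol%), toluene (degassed), 100 °C
Reagents that add atoms: none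
Why: Migita–Kosugi–Stille coupling, in which zerovalent palladium inserts into the formyl-activated C–Br bond and the allylic stannane delivers the prenyl group at its tin-bearing carbon under neutral, fluoride-free conditions that spare the aryl silyl ether and the aldehyde.

Step 3
Reactants: 4 4-(TBSO)-3-prenylbenzaldehyde; 5 2,2-dimethyl-1,3-dioxolan-4-one
Product: 8 (5Z)-5-{[4-(TBSO)-3-prenylphenyl]methylidene}-2,2-dimethyl-1,3-dioxolan-4-one, via lithium aldolate 6 (not isolated), via aldol mesylate 7 (not isolated)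
Conditions: 5 (1.5 equiv), LiN(iPr)2 (1.5 equiv), THF, −78 °C, 10 min; then 4; then MsCl (1.6 equiv), −78 → 0 °C; then DBU (3 equiv), 0 °C → rt
Reagents that add atoms: none
Why: Lithium enolate aldol addition of the glycolate acetonide to the non-enolisable aldehyde, then O-mesylation and E1cB elimination, gives the conjugated arylidene as the thermodynamic Z isomer; no stereocenter remains.

Step 4
Reactants: 8 (5Z)-5-{[4-(TBSO)-3-prenylphenyl]methylidene}-2,2-dimethyl-1,3-dioxolan-4-one
Product: 9 methyl 3-[4-(TBSO)-3-prenylphenyl]-2-oxopropanoate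
Conditions: MeOH (10 equiv), DMAP (20 mol%), CH2Cl2, rt
Reagents that add atoms: methanol, CO
Why: Nucleophile-catalysed alcoholysis of the activated acetal lactone (acyl transfer) expels acetone and the enol oxygen to release the α-keto ester, mostly as its Z-enol, under conditions too weakly basic to cleave the aryl silyl ether.

Step 5
Reactants: 10 3-bromo-4,5-dihydroxybenzaldehyde
Product: 11 3-bromo-4,5-bis(TBSO)benzaldehyde
Conditions: TBSCl (2.5 equiv), imidazole (5 equiv), DMF, rt
Reagents that add atoms: tert-butyldimethylsilyl chloride (TBSCl), CC(C)(C)[Si](C)(C)Cl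
Why: Double imidazole-promoted silylation protects the oxidation-prone catechol as a bis-silyl ether that is removed at the end together with the third TBS group.

Step 6
Reactants: 11 3-bromo-4,5-bis(TBSO)benzaldehyde; 3 tributyl(3-methylbut-2-en-1-yl)stannane
Product: 12 3,4-bis(TBSO)-5-prenylbenzaldehyde
Conditions: Pd(PPh3)4 (8 mol%), toluene (degassed), 105 °C
Reagents that add atoms: none
Why: Migita–Kosugi–Stille coupling as in step 2, with zerovalent palladium inserting into the C–Br bond next to the silyloxy group and the prenyl group transferred from tin without base or fluoride.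

Step 7
Reactants: 12 3,4-bis(TBSO)-5-prenylbenzaldehyde; 5 2,2-dimethyl-1,3-dioxolan-4-one
Product: 15 (5Z)-5-{[3,4-bis(TBSO)-5-prenylphenyl]methylidene}-2,2-dimethyl-1,3-dioxolan-4-one, via lithium aldolate 13 (not isolated), via aldol mesylate 14 (not isolated)
Conditions: 5 (1.5 equiv), LiN(iPr)2 (1.5 equiv), THF, −78 °C, 10 min; then 12; then MsCl (1.6 equiv), −78 → 0 °C; then DBU (3 equiv), 0 °C → rt
Reagents that add atoms: none
Why: The same enolate aldol, mesylation and E1cB elimination sequence as step 3 gives the Z-arylidene dioxolanone, a masked arylpyruvate that has no electrophilic ketone and no acidic C–H.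

Step 8
Reactants: 15 (5Z)-5-{[3,4-bis(TBSO)-5-prenylphenyl]methylidene}-2,2-dimethyl-1,3-dioxolan-4-one; 9 methyl 3-[4-(TBSO)-3-prenylphenyl]-2-oxopropanoate
Product: 18 methyl (2R)-3-[3,4-bis(TBSO)-5-prenylphenyl]-2-{[4-(TBSO)-3-prenylphenyl]methyl}-4-hydroxy-5-oxo-2,5-dihydrofuran-2-carboxylate, via nitrophenyl enol ester 16 (not isolated), via aldol adduct 17 (not isolated)
Conditions: quinine-derived 3,5-bis(trifluoromethyl)phenyl squaramide, i.e. 3-{[3,5-bis(trifluoromethyl)phenyl]amino}-4-{[(8α,9S)-6′-methoxycinchonan-9-yl]amino}cyclobut-3-ene-1,2-dione (10 mol%), 4-nitrophenol (20 mol%), 9 (1.5 equiv), 15 added over 6 h, toluene, 4 Å molecular sieves, 0 °C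
Reagents that add atoms: none
Why: Proposed new method: a relay-catalysed crossed arylpyruvate aldol–lactonization in which the catalyst's quinuclidine deprotonates the catalytic 4-nitrophenol and the phenoxide opens the squaramide-activated dioxolanone 15 with loss of acetone, unveiling the enolate of the activated ester 16 only at catalyst-level concentration; this enolate, as a chiral ammonium ion pair, adds through its benzylic carbon to the Re face (O > CO2Me > CH2Ar) of the keto tautomer of 9, which the squaramide N–H pair holds by two-point hydrogen bonding to the s-cis 1,2-dicarbonyl, setting C2 as (R) in 17; the tertiary hydroxyl then closes onto the 4-nitrophenyl ester faster than retro-aldol, returning the phenoxide, and the keto lactone enolizes to erase the second stereocenter; the roles are fixed because 15 cannot act as a ketone or self-condense, whereas adducts in which 9 is the nucleophile carry only a methyl ester, close slowly and revert; the closest known reaction types are the amine-catalysed aldol–lactonization of α-keto esters to isotetronic acids, bifunctional cinchona-catalysed face-selective additions to α-keto esters, bifunctional-catalyst alcoholysis of azlactones and aryloxide-rebound acyl-transfer catalysis.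

Step 9
Reactants: 18 methyl (2R)-3-[3,4-bis(TBSO)-5-prenylphenyl]-2-{[4-(TBSO)-3-prenylphenyl]methyl}-4-hydroxy-5-oxo-2,5-dihydrofuran-2-carboxylate
Product: 19 methyl (2R)-3-[3,4-dihydroxy-5-(3-methylbut-2-en-1-yl)phenyl]-4-hydroxy-2-{[4-hydroxy-3-(3-methylbut-2-en-1-yl)phenyl]methyl}-5-oxo-2,5-dihydrofuran-2-carboxylate
Conditions: Bu4NF (3.3 equiv), AcOH (3.5 equiv), THF, 0 °C, argon
Reagents that add atoms: none
Why: Fluoride-induced desilylation cleaves the three aryl O–Si bonds, while the acetic acid buffer protects the methyl ester and lactone, avoids base-mediated air oxidation of the catechol and acid-catalysed chroman formation from the ortho-prenyl phenols, and leaves the non-enolisable quaternary (R) center untouched.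

## Compound list

1 | 3-bromo-4-hydroxybenzaldehyde | O=Cc1ccc(O)c(Br)c1 | starting material
2 | 3-bromo-4-(TBSO)benzaldehyde | O=Cc1ccc(O[Si](C)(C)C(C)(C)C)c(Br)c1 | intermediate
3 | tributyl(3-methylbut-2-en-1-yl)stannane | CCCC[Sn](CCCC)(CCCC)CC=C(C)C | starting material
4 | 4-(TBSO)-3-prenylbenzaldehyde | O=Cc1ccc(O[Si](C)(C)C(C)(C)C)c(CC=C(C)C)c1 | intermediate
5 | 2,2-dimethyl-1,3-dioxolan-4-one | CC1(C)OCC(=O)O1 | starting material
6 | lithium [4-(TBSO)-3-prenylphenyl](2,2-dimethyl-5-oxo-1,3-dioxolan-4-yl)methanolate (racemic, both diastereomers) | CC1(C)OC(C([O-])c2ccc(O[Si](C)(C)C(C)(C)C)c(CC=C(C)C)c2)C(=O)O1.[Li+] | intermediate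
7 | [4-(TBSO)-3-prenylphenyl](2,2-dimethyl-5-oxo-1,3-dioxolan-4-yl)methyl methanesulfonate (racemic, both diastereomers) | CC1(C)OC(C(OS(C)(=O)=O)c2ccc(O[Si](C)(C)C(C)(C)C)c(CC=C(C)C)c2)C(=O)O1 | intermediate
8 | (5Z)-5-{[4-(TBSO)-3-prenylphenyl]methylidene}-2,2-dimethyl-1,3-dioxolan-4-one | CC1(C)O/C(=C\c2ccc(O[Si](C)(C)C(C)(C)C)c(CC=C(C)C)c2)C(=O)O1 | intermediate
9 | methyl 3-[4-(TBSO)-3-prenylphenyl]-2-oxopropanoate (keto form drawn; mainly Z-enol in solution) | COC(=O)C(=O)Cc1ccc(O[Si](C)(C)C(C)(C)C)c(CC=C(C)C)c1 | intermediate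
10 | 3-bromo-4,5-dihydroxybenzaldehyde | O=Cc1cc(O)c(O)c(Br)c1 | starting material
11 | 3-bromo-4,5-bis(TBSO)benzaldehyde | O=Cc1cc(O[Si](C)(C)C(C)(C)C)c(O[Si](C)(C)C(C)(C)C)c(Br)c1 | intermediate
12 | 3,4-bis(TBSO)-5-prenylbenzaldehyde | O=Cc1cc(O[Si](C)(C)C(C)(C)C)c(O[Si](C)(C)C(C)(C)C)c(CC=C(C)C)c1 | intermediate
13 | lithium [3,4-bis(TBSO)-5-prenylphenyl](2,2-dimethyl-5-oxo-1,3-dioxolan-4-yl)methanolate (racemic, both diastereomers) | CC1(C)OC(C([O-])c2cc(O[Si](C)(C)C(C)(C)C)c(O[Si](C)(C)C(C)(C)C)c(CC=C(C)C)c2)C(=O)O1.[Li+] | intermediate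
14 | [3,4-bis(TBSO)-5-prenylphenyl](2,2-dimethyl-5-oxo-1,3-dioxolan-4-yl)methyl methanesulfonate (racemic, both diastereomers) | CC1(C)OC(C(OS(C)(=O)=O)c2cc(O[Si](C)(C)C(C)(C)C)c(O[Si](C)(C)C(C)(C)C)c(CC=C(C)C)c2)C(=O)O1 | intermediate
15 | (5Z)-5-{[3,4-bis(TBSO)-5-prenylphenyl]methylidene}-2,2-dimethyl-1,3-dioxolan-4-one | CC1(C)O/C(=C\c2cc(O[Si](C)(C)C(C)(C)C)c(O[Si](C)(C)C(C)(C)C)c(CC=C(C)C)c2)C(=O)O1 | intermediate
16 | 4-nitrophenyl (2Z)-3-[3,4-bis(TBSO)-5-prenylphenyl]-2-hydroxyprop-2-enoate | O/C(=C\c1cc(O[Si](C)(C)C(C)(C)C)c(O[Si](C)(C)C(C)(C)C)c(CC=C(C)C)c1)C(=O)Oc1ccc(cc1)[N+](=O)[O-] | intermediate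
17 | 1-methyl 5-(4-nitrophenyl) (2R)-3-[3,4-bis(TBSO)-5-prenylphenyl]-2-{[4-(TBSO)-3-prenylphenyl]methyl}-2-hydroxy-4-oxopentanedioate (both C3 epimers) | COC(=O)[C@](Cc1ccc(O[Si](C)(C)C(C)(C)C)c(CC=C(C)C)c1)(O)C(c1cc(O[Si](C)(C)C(C)(C)C)c(O[Si](C)(C)C(C)(C)C)c(CC=C(C)C)c1)C(=O)C(=O)Oc1ccc(cc1)[N+](=O)[O-] | intermediate
18 | methyl (2R)-3-[3,4-bis(TBSO)-5-prenylphenyl]-2-{[4-(TBSO)-3-prenylphenyl]methyl}-4-hydroxy-5-oxo-2,5-dihydrofuran-2-carboxylate | COC(=O)[C@]1(Cc2ccc(O[Si](C)(C)C(C)(C)C)c(CC=C(C)C)c2)OC(=O)C(O)=C1c1cc(O[Si](C)(C)C(C)(C)C)c(O[Si](C)(C)C(C)(C)C)c(CC=C(C)C)c1 | intermediate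
19 | methyl (2R)-3-[3,4-dihydroxy-5-(3-methylbut-2-en-1-yl)phenyl]-4-hydroxy-2-{[4-hydroxy-3-(3-methylbut-2-en-1-yl)phenyl]methyl}-5-oxo-2,5-dihydrofuran-2-carboxylate | COC(=O)[C@]1(Cc2ccc(O)c(CC=C(C)C)c2)OC(=O)C(O)=C1c1cc(O)c(O)c(CC=C(C)C)c1 | target

## Step count and risks

Total step count: 9. Longest linear sequence: 6 (steps 1, 2, 3, 4, 8, 9).

**Step 8 (the proposed relay aldol–lactonization).** It can fail in three ways: phenolysis of 15 may be too slow, proton shuffling between the enols may erode the role assignment, or the facial selectivity may be modest or reversed. For a reversed sense of induction the first adjustment is the quinidine-derived pseudoenantiomeric squaramide. The fallback uses known chemistry; it sets out from 15 and 9 and comes back to the route at 18. Compound 15 is opened with MeOH and DMAP as in step 4 to give methyl 3-[3,4-bis(TBSO)-5-prenylphenyl]-2-oxopropanoate F1. F1 and an excess of 9 are then condensed with DBU in MeCN at 0 °C, which is the established base-promoted arylpyruvate aldol–lactonization run with two partners. The racemic crossed butenolide, racemic methyl 3-[3,4-bis(TBSO)-5-prenylphenyl]-2-{[4-(TBSO)-3-prenylphenyl]methyl}-4-hydroxy-5-oxo-2,5-dihydrofuran-2-carboxylate F2, is separated from the homo-condensation products by chromatography. It is then resolved by preparative HPLC on a chiral stationary phase to give 18. This is low-yielding (a statistical mixture) but secure.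

**Step 7 (and its twin, step 3).** The lithium enolate of 5 is thermally fragile and the aldolate can revert before mesylation. The fallback replaces the aldol/elimination by a Wittig olefination; it sets out from 5 and 12 and comes back at 15. Radical bromination of 5 (N-bromosuccinimide, AIBN, PhCF3, reflux) gives 5-bromo-2,2-dimethyl-1,3-dioxolan-4-one F3. PPh3 in toluene converts it into (2,2-dimethyl-5-oxo-1,3-dioxolan-4-yl)triphenylphosphonium bromide F4. Et3N then gives the stabilised ylide 2,2-dimethyl-5-(triphenyl-λ5-phosphanylidene)-1,3-dioxolan-4-one F5. F5 olefinates 12 in toluene at 80 °C to give 15. The same ylide serves the 4 → 8 conversion.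

**Step 6 (Stille prenylation of the crowded bromide).** Oxidative addition next to two silyloxy groups may be slow, and transfer through the far allyl terminus would give the 1,1-dimethylallyl isomer. The fallback installs the prenyl group in two stages; it sets out from 11 and comes back at 12. Stille coupling of 11 with allyltributylstannane (Pd(PPh3)4, toluene, 100 °C), for which the two allyl termini are identical, gives 3,4-bis(TBSO)-5-(prop-2-en-1-yl)benzaldehyde F6. Olefin cross-metathesis of F6 in 2-methylbut-2-ene at 40 °C with the second-generation Grubbs catalyst, RuCl2(H2IMes)(PCy3)(=CHPh) at 5 mol%, converts the allyl group into the prenyl group of 12.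

Further compounds

F1 | step 8 | methyl 3-[3,4-bis(TBSO)-5-prenylphenyl]-2-oxopropanoate | COC(=O)C(=O)Cc1cc(O[Si](C)(C)C(C)(C)C)c(O[Si](C)(C)C(C)(C)C)c(CC=C(C)C)c1
F2 | step 8 | racemic methyl 3-[3,4-bis(TBSO)-5-prenylphenyl]-2-{[4-(TBSO)-3-prenylphenyl]methyl}-4-hydroxy-5-oxo-2,5-dihydrofuran-2-carboxylate | COC(=O)C1(Cc2ccc(O[Si](C)(C)C(C)(C)C)c(CC=C(C)C)c2)OC(=O)C(O)=C1c1cc(O[Si](C)(C)C(C)(C)C)c(O[Si](C)(C)C(C)(C)C)c(CC=C(C)C)c1
F3 | step 7 | 5-bromo-2,2-dimethyl-1,3-dioxolan-4-one | CC1(C)OC(Br)C(=O)O1
F4 | step 7 | (2,2-dimethyl-5-oxo-1,3-dioxolan-4-yl)triphenylphosphonium bromide | CC1(C)OC([P+](c2ccccc2)(c2ccccc2)c2ccccc2)C(=O)O1.[Br-]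
F5 | step 7 | 2,2-dimethyl-5-(triphenyl-λ5-phosphanylidene)-1,3-dioxolan-4-one | CC1(C)OC(=P(c2ccccc2)(c2ccccc2)c2ccccc2)C(=O)O1
F6 | step 6 | 3,4-bis(TBSO)-5-(prop-2-en-1-yl)benzaldehyde | O=Cc1cc(O[Si](C)(C)C(C)(C)C)c(O[Si](C)(C)C(C)(C)C)c(CC=C)c1
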